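**Retrosynthetic overview**
- Last bond: Stille union at nonatetraenyl C4–C5 of a lactone-bearing (E,E)-dienyl iodide and a pyran-bearing (E,E)-dienylstannane.
- Lactone half: the γ-lactone is closed by acid from a γ-hydroxy amide; its quaternary carbon and the neighbouring CH(Me) come from an Eschenmoser–Claisen [3,3] shift of an (E)-allylic alcohol with 1,3-chirality transfer.
- That allylic alcohol: CrCl2/NiCl2 coupling of an E-vinyl iodide (dimethyl L-malate, Fráter–Seebach methylation, Negishi carboalumination) with (S)-glyceraldehyde acetonide.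
- Pyran half: ring and C6 stereocentre are bought as di-O-acetyl-L-rhamnal; Ferrier-type C-alkynylation (2,6-trans), carboalumination/iodination, then two methyl additions around an oxidative [3,3] chromate transposition.
- Ring order: the dihydropyran is present from the start, the γ-lactone is formed after the Claisen step, and the two halves are joined last.

Assumption: dimethyl L-malate, (S)-glyceraldehyde acetonide, 3,4-di-O-acetyl-L-rhamnal, N,N-dimethylpropionamide dimethyl acetal, the Bestmann–Ohira reagent and (E)-1,2-bis(tributylstannyl)ethene are taken as purchasable.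

**Route**

Step 1
Reactants: 1 dimethyl (S)-malate
Product: 3 dimethyl (2S,3R)-2-hydroxy-3-methylbutanedioate, via dilithium enolate 2 (not isolated)
Conditions: LiN(i-Pr)2 (2.2 equiv), THF, −78 to −20 °C; MeI, −78 to 0 °C; H2O
Reagents that add atoms: iodomethane, CI
Why: Fráter–Seebach alkylation, in which the chelated alkoxide-enolate is methylated anti to the carbinol substituent, so the malate stereocentre sets the new (3R) centre (about 10:1).

Step 2
Reactants: 3 dimethyl (2S,3R)-2-hydroxy-3-methylbutanedioate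
Product: 4 dimethyl (2S,3R)-2-[(tert-butyldimethylsilyl)oxy]-3-methylbutanedioate
Conditions: TBSOTf, 2,6-lutidine, CH2Cl2, 0 °C
Reagents that add atoms: tert-butyldimethylsilyl trifluoromethanesulfonate, CC(C)(C)[Si](C)(C)OS(=O)(=O)C(F)(F)F
Why: Silyl ether formation with the reactive triflate masks the hindered secondary alcohol for the organometallic steps without touching a stereocentre.

Step 3
Reactants: 4 dimethyl (2S,3R)-2-[(tert-butyldimethylsilyl)oxy]-3-methylbutanedioate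
Product: 6 methyl (2R,3S)-3-[(tert-butyldimethylsilyl)oxy]-2-methylpent-4-ynoate, via aldehyde 5 (not isolated)
Conditions: i-Bu2AlH (1.05 equiv), CH2Cl2, −78 °C; then MeOH, K2CO3, (MeO)2P(O)C(N2)COMe, −78 °C to rt
Reagents that add atoms: dimethyl (1-diazo-2-oxopropyl)phosphonate, COP(=O)(OC)C(=[N+]=[N-])C(C)=O
Why: The ester next to the silyloxy group is the more electrophilic and is half-reduced at −78 °C, and the released aldehyde is homologated in the same pot by the Seyferth–Gilbert/Bestmann–Ohira reaction under conditions too mild to epimerise either centre.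

Step 4
Reactants: 6 methyl (2R,3S)-3-[(tert-butyldimethylsilyl)oxy]-2-methylpent-4-ynoate
Product: 8 methyl (2R,3S,4E)-3-[(tert-butyldimethylsilyl)oxy]-5-iodo-2,4-dimethylpent-4-enoate, via alkenylalane 7 (not isolated)
Conditions: AlMe3 (2.5 equiv), Cp2ZrCl2 (0.25 equiv), CH2Cl2, 0 °C to rt; then I2, THF, −30 °C
Reagents that add atoms: trimethylaluminium, C[Al](C)C; iodine, II
Why: Negishi zirconium-catalysed carboalumination adds Me and Al syn with methyl on the internal carbon, and iodinolysis with retention gives only the E-iodoalkene.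

Step 5
Reactants: 8 methyl (2R,3S,4E)-3-[(tert-butyldimethylsilyl)oxy]-5-iodo-2,4-dimethylpent-4-enoate; 9 (4S)-2,2-dimethyl-1,3-dioxolane-4-carbaldehyde
Product: 10 methyl (2R,3S,4E,6R)-3-[(tert-butyldimethylsilyl)oxy]-6-[(4S)-2,2-dimethyl-1,3-dioxolan-4-yl]-6-hydroxy-2,4-dimethylhex-4-enoate
Conditions: CrCl2 (4 equiv), NiCl2 (1 mol %), DMSO, rt
Reagents that add atoms: none
Why: Nozaki–Hiyama–Kishi coupling tolerates the ester and silyl ether, and the alkenyl group adds to the α-alkoxy aldehyde in the Felkin–Anh (anti) sense, so the stereocentre of 9 sets the (6R) carbinol (about 4:1 expected, minor epimer removed by chromatography).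

Step 6
Reactants: 10 methyl (2R,3S,4E,6R)-3-[(tert-butyldimethylsilyl)oxy]-6-[(4S)-2,2-dimethyl-1,3-dioxolan-4-yl]-6-hydroxy-2,4-dimethylhex-4-enoate; 11 1,1-dimethoxy-N,N-dimethylpropan-1-amine
Product: 13 methyl (2R,3S,4R,5E)-3-[(tert-butyldimethylsilyl)oxy]-4-[(2R)-1-(dimethylamino)-1-oxopropan-2-yl]-6-[(4R)-2,2-dimethyl-1,3-dioxolan-4-yl]-2,4-dimethylhex-5-enoate, via ketene N,O-acetal 12 (not isolated)
Conditions: 11 (4 equiv), xylene, 140 °C, MeOH distilled off
Reagents that add atoms: none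
Why: Eschenmoser–Claisen [3,3]-sigmatropic rearrangement, in which the (Z)-ketene N,O-acetal (methyl cis to the allylic oxygen) reacts through a chair with the dioxolanyl group equatorial, so the (6R) carbinol and E-alkene are translated suprafacially into the (4R) quaternary carbon, the (2R) amide α-carbon and a new E-alkene under neutral conditions that spare the methyl ester.

Step 7
Reactants: 13 methyl (2R,3S,4R,5E)-3-[(tert-butyldimethylsilyl)oxy]-4-[(2R)-1-(dimethylamino)-1-oxopropan-2-yl]-6-[(4R)-2,2-dimethyl-1,3-dioxolan-4-yl]-2,4-dimethylhex-5-enoate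
Product: 15 methyl (2R)-2-[(2S,3R,4R)-3-[(1E,3R)-3,4-dihydroxybut-1-en-1-yl]-3,4-dimethyl-5-oxooxolan-2-yl]propanoate, via hydroxy amide 14 (not isolated)
Conditions: HCl (1.25 M in MeOH), 45 °C
Reagents that add atoms: none
Why: Acid methanolysis removes the acetonide and the silyl ether, and the freed γ-hydroxyl then attacks the protonated amide (5-exo lactonisation with loss of dimethylamine) without touching any stereocentre or the methyl ester.

Step 8
Reactants: 15 methyl (2R)-2-[(2S,3R,4R)-3-[(1E,3R)-3,4-dihydroxybut-1-en-1-yl]-3,4-dimethyl-5-oxooxolan-2-yl]propanoate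
Product: 16 methyl (2R)-2-[(2S,3R,4R)-3,4-dimethyl-5-oxo-3-[(1E)-3-oxoprop-1-en-1-yl]oxolan-2-yl]propanoate
Conditions: NaIO4, THF/H2O (pH 7), 0 °C
Reagents that add atoms: none
Why: Periodate glycol cleavage excises the spent relay stereocentre and leaves the E-enal under neutral conditions.

Step 9
Reactants: 16 methyl (2R)-2-[(2S,3R,4R)-3,4-dimethyl-5-oxo-3-[(1E)-3-oxoprop-1-en-1-yl]oxolan-2-yl]propanoate
Product: 17 methyl (2R)-2-[(2S,3R,4R)-3-[(1E,3E)-4-iodobuta-1,3-dien-1-yl]-3,4-dimethyl-5-oxooxolan-2-yl]propanoate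
Conditions: CrCl2 (6 equiv), CHI3 (2 equiv), THF, 0 °C to rt
Reagents that add atoms: iodoform, IC(I)I
Why: Takai iodo-olefination is E-selective and non-basic, so the lactone α-centre and the ester α-centre are not epimerised.

Step 10
Reactants: 18 3,4-di-O-acetyl-L-rhamnal; 19 bis(trimethylsilyl)acetylene
Product: 20 (2S,3R,6R)-2-methyl-6-[(trimethylsilyl)ethynyl]-3,6-dihydro-2H-pyran-3-yl acetate
Conditions: SnCl4 (1.0 equiv), CH2Cl2, −20 °C
Reagents that add atoms: none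
Why: Ferrier-type C-glycosylation, in which the Lewis acid ionises the allylic acetate and the silylacetylene attacks ipso to silicon on the face anti to the ring methyl, giving the 2,6-trans C-alkynyl dihydropyran.

Step 11
Reactants: 20 (2S,3R,6R)-2-methyl-6-[(trimethylsilyl)ethynyl]-3,6-dihydro-2H-pyran-3-yl acetate
Product: 21 (2S,3R,6R)-6-ethynyl-2-methyl-3,6-dihydro-2H-pyran-3-ol
Conditions: K2CO3 (0.2 equiv), MeOH, rt
Reagents that add atoms: none
Why: Base-catalysed methanolysis removes the acetate and the alkynyl silane together without affecting either ring stereocentre.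

Step 12
Reactants: 21 (2S,3R,6R)-6-ethynyl-2-methyl-3,6-dihydro-2H-pyran-3-ol
Product: 23 (2S,3R,6R)-6-[(1E)-1-iodoprop-1-en-2-yl]-2-methyl-3,6-dihydro-2H-pyran-3-ol, via alkenylalane 22 (not isolated)
Conditions: AlMe3 (3.5 equiv), Cp2ZrCl2 (0.25 equiv), CH2Cl2, 0 °C to rt; then I2, THF, −30 °C; H2O
Reagents that add atoms: trimethylaluminium, C[Al](C)C; iodine, II
Why: Negishi carboalumination of the alkyne (hydroxyl carried as its aluminium alkoxide) followed by iodinolysis gives the E-2-methylalkenyl iodide with methyl on the carbon attached to the ring.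

Step 13
Reactants: 23 (2S,3R,6R)-6-[(1E)-1-iodoprop-1-en-2-yl]-2-methyl-3,6-dihydro-2H-pyran-3-ol
Product: 24 (2S,6R)-6-[(1E)-1-iodoprop-1-en-2-yl]-2-methyl-2H-pyran-3(6H)-one
Conditions: Dess–Martin periodinane, CH2Cl2, 0 °C to rt
Reagents that add atoms: none
Why: Dess–Martin oxidation of the allylic alcohol gives the enone under near-neutral conditions that leave the α-alkoxy centre and the vinyl iodide intact.

Step 14
Reactants: 24 (2S,6R)-6-[(1E)-1-iodoprop-1-en-2-yl]-2-methyl-2H-pyran-3(6H)-one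
Product: 25 (2S,6R)-6-[(1E)-1-iodoprop-1-en-2-yl]-2,3-dimethyl-3,6-dihydro-2H-pyran-3-ol (C3 epimers)
Conditions: MeMgBr, THF, −78 °C
Reagents that add atoms: methylmagnesium bromide, C[Mg]Br
Why: Grignard 1,2-addition to the enone installs the future C5 methyl; the new carbinol configuration is immaterial because this carbon becomes sp2 in the next step.

Step 15
Reactants: 25 (2S,6R)-6-[(1E)-1-iodoprop-1-en-2-yl]-2,3-dimethyl-3,6-dihydro-2H-pyran-3-ol
Product: 26 (2S,6S)-2-[(1E)-1-iodoprop-1-en-2-yl]-5,6-dimethyl-2H-pyran-3(6H)-one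
Conditions: [C5H5NH][CrO3Cl] (pyridinium chlorochromate), 4 Å molecular sieves, CH2Cl2, rt
Reagents that add atoms: pyridinium chlorochromate, [O-][Cr](=O)(=O)Cl.c1cc[nH+]cc1
Why: Babler–Dauben oxidative transposition, in which a [3,3]-sigmatropic shift moves the oxygen across the allyl system and the resulting secondary position is oxidised, giving the transposed enone with the methyl on the ring alkene.

Step 16
Reactants: 26 (2S,6S)-2-[(1E)-1-iodoprop-1-en-2-yl]-5,6-dimethyl-2H-pyran-3(6H)-one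
Product: 27 (2S,3R,6S)-2-[(1E)-1-iodoprop-1-en-2-yl]-3,5,6-trimethyl-3,6-dihydro-2H-pyran-3-ol
Conditions: MeLi, CeCl3, THF, −78 °C
Reagents that add atoms: methyllithium, [Li]C
Why: Organocerium 1,2-addition is too weakly basic to enolise the α-alkoxy ketone, and axial attack on the half-chair with the 2-alkenyl group pseudo-equatorial and the 6-methyl pseudo-axial delivers methyl anti to the 6-methyl, which is the (3R) alcohol with methyl cis to the C2 substituent.

Step 17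
Reactants: 27 (2S,3R,6S)-2-[(1E)-1-iodoprop-1-en-2-yl]-3,5,6-trimethyl-3,6-dihydro-2H-pyran-3-ol; 28 (E)-1,2-bis(tributylstannyl)ethene
Product: 29 (2S,3R,6S)-3,5,6-trimethyl-2-[(2E,4E)-5-(tributylstannyl)penta-2,4-dien-2-yl]-3,6-dihydro-2H-pyran-3-ol
Conditions: 28 (3 equiv), PdCl2(MeCN)2 (5 mol %), DMF, rt
Reagents that add atoms: none
Why: Stille coupling with excess distannane stops at mono-coupling and retains both alkene geometries, and the free tertiary alcohol is tolerated.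

Step 18
Reactants: 17 methyl (2R)-2-[(2S,3R,4R)-3-[(1E,3E)-4-iodobuta-1,3-dien-1-yl]-3,4-dimethyl-5-oxooxolan-2-yl]propanoate; 29 (2S,3R,6S)-3,5,6-trimethyl-2-[(2E,4E)-5-(tributylstannyl)penta-2,4-dien-2-yl]-3,6-dihydro-2H-pyran-3-ol
Product: 30 methyl (2R)-2-[(2S,3R,4R)-3-[(1E,3E,5E,7E)-8-[(2S,3R,6S)-3-hydroxy-3,5,6-trimethyl-3,6-dihydro-2H-pyran-2-yl]nona-1,3,5,7-tetraen-1-yl]-3,4-dimethyl-5-oxooxolan-2-yl]propanoate
Conditions: Pd2(dba)3 (5 mol %), AsPh3 (20 mol %), DMF, rt, dark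
Reagents that add atoms: none
Why: Stille sp2–sp2 coupling under neutral conditions joins the two dienes with retention of all four E geometries and needs no protecting groups.

**Compound list**
1 | dimethyl (S)-malate | COC(=O)C[C@H](O)C(=O)OC | starting material
2 | dilithium alkoxide-enolate of 1 (formed in the flask) | [Li+].[Li+].COC(=O)[C@@H]([O-])C=C([O-])OC | intermediate
3 | dimethyl (2S,3R)-2-hydroxy-3-methylbutanedioate | COC(=O)[C@H](C)[C@H](O)C(=O)OC | intermediate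
4 | dimethyl (2S,3R)-2-[(tert-butyldimethylsilyl)oxy]-3-methylbutanedioate | COC(=O)[C@H](C)[C@H](O[Si](C)(C)C(C)(C)C)C(=O)OC | intermediate
5 | methyl (2R,3S)-3-[(tert-butyldimethylsilyl)oxy]-2-methyl-4-oxobutanoate (formed in the flask) | COC(=O)[C@H](C)[C@H](O[Si](C)(C)C(C)(C)C)C=O | intermediate
6 | methyl (2R,3S)-3-[(tert-butyldimethylsilyl)oxy]-2-methylpent-4-ynoate | COC(=O)[C@H](C)[C@H](O[Si](C)(C)C(C)(C)C)C#C | intermediate
7 | methyl (2R,3S,4E)-3-[(tert-butyldimethylsilyl)oxy]-5-(dimethylalumanyl)-2,4-dimethylpent-4-enoate (formed in the flask) | COC(=O)[C@H](C)[C@H](O[Si](C)(C)C(C)(C)C)/C(C)=C/[Al](C)C | intermediate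
8 | methyl (2R,3S,4E)-3-[(tert-butyldimethylsilyl)oxy]-5-iodo-2,4-dimethylpent-4-enoate | COC(=O)[C@H](C)[C@H](O[Si](C)(C)C(C)(C)C)/C(C)=C/I | intermediate
9 | (4S)-2,2-dimethyl-1,3-dioxolane-4-carbaldehyde [(S)-glyceraldehyde acetonide] | O=C[C@@H]1COC(C)(C)O1 | starting material
10 | methyl (2R,3S,4E,6R)-3-[(tert-butyldimethylsilyl)oxy]-6-[(4S)-2,2-dimethyl-1,3-dioxolan-4-yl]-6-hydroxy-2,4-dimethylhex-4-enoate | COC(=O)[C@H](C)[C@H](O[Si](C)(C)C(C)(C)C)/C(C)=C/[C@@H](O)[C@@H]1COC(C)(C)O1 | intermediate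
11 | 1,1-dimethoxy-N,N-dimethylpropan-1-amine (N,N-dimethylpropionamide dimethyl acetal) | CCC(OC)(OC)N(C)C | starting material
12 | methyl (2R,3S,4E,6R)-3-[(tert-butyldimethylsilyl)oxy]-6-{[(1Z)-1-(dimethylamino)prop-1-en-1-yl]oxy}-6-[(4S)-2,2-dimethyl-1,3-dioxolan-4-yl]-2,4-dimethylhex-4-enoate (formed in the flask) | COC(=O)[C@H](C)[C@H](O[Si](C)(C)C(C)(C)C)/C(C)=C/[C@@H](O/C(=C\C)N(C)C)[C@@H]1COC(C)(C)O1 | intermediate
13 | methyl (2R,3S,4R,5E)-3-[(tert-butyldimethylsilyl)oxy]-4-[(2R)-1-(dimethylamino)-1-oxopropan-2-yl]-6-[(4R)-2,2-dimethyl-1,3-dioxolan-4-yl]-2,4-dimethylhex-5-enoate | COC(=O)[C@H](C)[C@H](O[Si](C)(C)C(C)(C)C)[C@](C)(/C=C/[C@@H]1COC(C)(C)O1)[C@@H](C)C(=O)N(C)C | intermediate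
14 | methyl (2R,3S,4R,5E,7R)-4-[(2R)-1-(dimethylamino)-1-oxopropan-2-yl]-3,7,8-trihydroxy-2,4-dimethyloct-5-enoate (formed in the flask) | COC(=O)[C@H](C)[C@H](O)[C@](C)(/C=C/[C@@H](O)CO)[C@@H](C)C(=O)N(C)C | intermediate
15 | methyl (2R)-2-[(2S,3R,4R)-3-[(1E,3R)-3,4-dihydroxybut-1-en-1-yl]-3,4-dimethyl-5-oxooxolan-2-yl]propanoate | COC(=O)[C@H](C)[C@@H]1OC(=O)[C@H](C)[C@@]1(C)/C=C/[C@@H](O)CO | intermediate
16 | methyl (2R)-2-[(2S,3R,4R)-3,4-dimethyl-5-oxo-3-[(1E)-3-oxoprop-1-en-1-yl]oxolan-2-yl]propanoate | COC(=O)[C@H](C)[C@@H]1OC(=O)[C@H](C)[C@@]1(C)/C=C/C=O | intermediate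
17 | methyl (2R)-2-[(2S,3R,4R)-3-[(1E,3E)-4-iodobuta-1,3-dien-1-yl]-3,4-dimethyl-5-oxooxolan-2-yl]propanoate | COC(=O)[C@H](C)[C@@H]1OC(=O)[C@H](C)[C@@]1(C)/C=C/C=C/I | intermediate
18 | 3,4-di-O-acetyl-L-rhamnal [(2S,3S,4S)-2-methyl-3,4-dihydro-2H-pyran-3,4-diyl diacetate] | C[C@@H]1OC=C[C@H](OC(C)=O)[C@H]1OC(C)=O | starting material
19 | bis(trimethylsilyl)acetylene | C[Si](C)(C)C#C[Si](C)(C)C | starting material
20 | (2S,3R,6R)-2-methyl-6-[(trimethylsilyl)ethynyl]-3,6-dihydro-2H-pyran-3-yl acetate | C[C@@H]1O[C@@H](C#C[Si](C)(C)C)C=C[C@H]1OC(C)=O | intermediate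
21 | (2S,3R,6R)-6-ethynyl-2-methyl-3,6-dihydro-2H-pyran-3-ol | C[C@@H]1O[C@@H](C#C)C=C[C@H]1O | intermediate
22 | {[(2S,3R,6R)-6-[(1E)-1-(dimethylalumanyl)prop-1-en-2-yl]-2-methyl-3,6-dihydro-2H-pyran-3-yl]oxy}(dimethyl)alumane (formed in the flask) | C[C@@H]1O[C@@H](/C(C)=C/[Al](C)C)C=C[C@H]1O[Al](C)C | intermediate
23 | (2S,3R,6R)-6-[(1E)-1-iodoprop-1-en-2-yl]-2-methyl-3,6-dihydro-2H-pyran-3-ol | C[C@@H]1O[C@@H](/C(C)=C/I)C=C[C@H]1O | intermediate
24 | (2S,6R)-6-[(1E)-1-iodoprop-1-en-2-yl]-2-methyl-2H-pyran-3(6H)-one | C[C@@H]1O[C@@H](/C(C)=C/I)C=CC1=O | intermediate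
25 | (2S,6R)-6-[(1E)-1-iodoprop-1-en-2-yl]-2,3-dimethyl-3,6-dihydro-2H-pyran-3-ol (both C3 epimers) | C[C@@H]1O[C@@H](/C(C)=C/I)C=CC1(C)O | intermediate
26 | (2S,6S)-2-[(1E)-1-iodoprop-1-en-2-yl]-5,6-dimethyl-2H-pyran-3(6H)-one | C[C@@H]1O[C@@H](/C(C)=C/I)C(=O)C=C1C | intermediate
27 | (2S,3R,6S)-2-[(1E)-1-iodoprop-1-en-2-yl]-3,5,6-trimethyl-3,6-dihydro-2H-pyran-3-ol | C[C@@H]1O[C@@H](/C(C)=C/I)[C@](C)(O)C=C1C | intermediate
28 | (E)-1,2-bis(tributylstannyl)ethene | CCCC[Sn](CCCC)(CCCC)/C=C/[Sn](CCCC)(CCCC)CCCC | starting material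
29 | (2S,3R,6S)-3,5,6-trimethyl-2-[(2E,4E)-5-(tributylstannyl)penta-2,4-dien-2-yl]-3,6-dihydro-2H-pyran-3-ol | C[C@@H]1O[C@@H](/C(C)=C/C=C/[Sn](CCCC)(CCCC)CCCC)[C@](C)(O)C=C1C | intermediate
30 | methyl (2R)-2-[(2S,3R,4R)-3-[(1E,3E,5E,7E)-8-[(2S,3R,6S)-3-hydroxy-3,5,6-trimethyl-3,6-dihydro-2H-pyran-2-yl]nona-1,3,5,7-tetraen-1-yl]-3,4-dimethyl-5-oxooxolan-2-yl]propanoate | COC(=O)[C@H](C)[C@@H]1OC(=O)[C@H](C)[C@@]1(C)/C=C/C=C/C=C/C=C(\C)[C@@H]1O[C@@H](C)C(C)=C[C@@]1(C)O | target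

**Count and risk**

Total steps: 18. Longest linear sequence: 10 (steps 1–9, then step 18).

Most likely to fail:

Step 6 (thermal Claisen onto a trisubstituted alkene, creating a quaternary carbon beside a silyloxy-bearing centre; elimination to a diene may compete). Fallback: set out from 10 and acylate it ((EtCO)2O, DMAP, pyridine) to the propanoate methyl (2R,3S,4E,6R)-3-[(tert-butyldimethylsilyl)oxy]-6-[(4S)-2,2-dimethyl-1,3-dioxolan-4-yl]-2,4-dimethyl-6-(propanoyloxy)hex-4-enoate F5. LiN(i-Pr)2 (1.1 equiv) added to F5 with Me3SiCl/Et3N already present in THF at −78 °C deprotonates the unhindered propanoate CH2 and gives the (E)-O-trimethylsilyl ketene acetal of F5 F6. On warming to rt this undergoes the Ireland–Claisen [3,3] shift (same chair, same methyl-cis-to-oxygen geometry) to the trimethylsilyl ester of the rearranged acid F7. Aqueous work-up gives (2R,3R,4S,5R)-4-[(tert-butyldimethylsilyl)oxy]-3-{(E)-2-[(4R)-2,2-dimethyl-1,3-dioxolan-4-yl]ethenyl}-6-methoxy-2,3,5-trimethyl-6-oxohexanoic acid F8. Methanolic HCl as in step 7 desilylates, removes the acetonide and lactonises, and the route is rejoined at 15.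

Step 5 (only moderate Felkin–Anh selectivity is expected at the carbinol that later controls the Claisen). Fallback: set out from 8, couple with 9 as in step 5 and take 10 together with its epimer methyl (2R,3S,4E,6S)-3-[(tert-butyldimethylsilyl)oxy]-6-[(4S)-2,2-dimethyl-1,3-dioxolan-4-yl]-6-hydroxy-2,4-dimethylhex-4-enoate F3 without separation. Dess–Martin oxidation converts both into the single enone methyl (2R,3S,4E)-3-[(tert-butyldimethylsilyl)oxy]-6-[(4S)-2,2-dimethyl-1,3-dioxolan-4-yl]-2,4-dimethyl-6-oxohex-4-enoate F4. Zn(BH4)2 in Et2O at −30 °C reduces it 1,2 through the chelate between the ketone and the dioxolane oxygen, which gives the anti (6R) alcohol, and the route is rejoined at 10.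

Step 3 (regioselective half-reduction of one of two methyl esters, telescoped into the homologation). Fallback: set out from 3 and convert the α-hydroxy ester selectively, through its aluminium alkoxide, into the Weinreb amide (MeNH(OMe)·HCl, AlMe3, CH2Cl2): methyl (2R,3S)-3-hydroxy-4-[methoxy(methyl)amino]-2-methyl-4-oxobutanoate F1. Silylation (TBSOTf, 2,6-lutidine) gives methyl (2R,3S)-3-[(tert-butyldimethylsilyl)oxy]-4-[methoxy(methyl)amino]-2-methyl-4-oxobutanoate F2. i-Bu2AlH at −78 °C reduces only the amide to aldehyde 5, which is isolated and homologated with the Bestmann–Ohira reagent, and the route is rejoined at 6.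

**Further compounds**
F1 | step 3 | methyl (2R,3S)-3-hydroxy-4-[methoxy(methyl)amino]-2-methyl-4-oxobutanoate | COC(=O)[C@H](C)[C@H](O)C(=O)N(C)OC
F2 | step 3 | methyl (2R,3S)-3-[(tert-butyldimethylsilyl)oxy]-4-[methoxy(methyl)amino]-2-methyl-4-oxobutanoate | COC(=O)[C@H](C)[C@H](O[Si](C)(C)C(C)(C)C)C(=O)N(C)OC
F3 | step 5 | methyl (2R,3S,4E,6S)-3-[(tert-butyldimethylsilyl)oxy]-6-[(4S)-2,2-dimethyl-1,3-dioxolan-4-yl]-6-hydroxy-2,4-dimethylhex-4-enoate | COC(=O)[C@H](C)[C@H](O[Si](C)(C)C(C)(C)C)/C(C)=C/[C@H](O)[C@@H]1COC(C)(C)O1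
F4 | step 5 | methyl (2R,3S,4E)-3-[(tert-butyldimethylsilyl)oxy]-6-[(4S)-2,2-dimethyl-1,3-dioxolan-4-yl]-2,4-dimethyl-6-oxohex-4-enoate | COC(=O)[C@H](C)[C@H](O[Si](C)(C)C(C)(C)C)/C(C)=C/C(=O)[C@@H]1COC(C)(C)O1
F5 | step 6 | methyl (2R,3S,4E,6R)-3-[(tert-butyldimethylsilyl)oxy]-6-[(4S)-2,2-dimethyl-1,3-dioxolan-4-yl]-2,4-dimethyl-6-(propanoyloxy)hex-4-enoate | COC(=O)[C@H](C)[C@H](O[Si](C)(C)C(C)(C)C)/C(C)=C/[C@@H](OC(=O)CC)[C@@H]1COC(C)(C)O1
F6 | step 6 | (E)-O-trimethylsilyl ketene acetal of F5 | COC(=O)[C@H](C)[C@H](O[Si](C)(C)C(C)(C)C)/C(C)=C/[C@@H](O/C(O[Si](C)(C)C)=C\C)[C@@H]1COC(C)(C)O1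
F7 | step 6 | trimethylsilyl ester of the rearranged acid | COC(=O)[C@H](C)[C@H](O[Si](C)(C)C(C)(C)C)[C@](C)(/C=C/[C@@H]1COC(C)(C)O1)[C@@H](C)C(=O)O[Si](C)(C)C
F8 | step 6 | (2R,3R,4S,5R)-4-[(tert-butyldimethylsilyl)oxy]-3-{(E)-2-[(4R)-2,2-dimethyl-1,3-dioxolan-4-yl]ethenyl}-6-methoxy-2,3,5-trimethyl-6-oxohexanoic acid | COC(=O)[C@H](C)[C@H](O[Si](C)(C)C(C)(C)C)[C@](C)(/C=C/[C@@H]1COC(C)(C)O1)[C@@H](C)C(O)=O
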